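**Strategy.** The route rests on cutting the bond between the bridging methylene carbon (on C6 of the cyclohexadienone ring) and the aromatic carbon that lies between the two phenolic hydroxyls. This divides the target into two halves of similar size, butyrylfilicinic acid and 2,4-dihydroxy-6-methoxybutyrophenone. The key step joins them in one protecting-group-free operation. A Mannich base of the filicinic half carries the methylene carbon as CH2NMe2 on C6, the only ring C–H of that half. It loses dimethylamine to a 6-methylidene enetrione, which the arene captures at C3, the carbon activated by the 4-hydroxyl and the ketone-chelated 2-hydroxyl.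

Key step: step 5

Remark: the target has no stereocentre; the cyclohexadienone ring is drawn throughout in the enol tautomer of the target structure.

**Step 1**
Reactants: 1 phloroglucinol (benzene-1,3,5-triol); 2 butyronitrile (butanenitrile)
Product: 4 1-(2,4,6-trihydroxyphenyl)butan-1-one, via phloroglucinol ketiminium chloride 3 (not isolated)
Conditions: ZnCl2 (0.3 equiv), HCl (g), Et2O, 0 °C; then H2O, reflux
Reagents that add atoms: water, O
Why: Hoesch acylation, in which the nitrile activated by HCl/ZnCl2 attacks the electron-rich arene once only because the ketiminium salt 3 deactivates the ring, and hydrolysis of 3 should give the aryl ketone.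

**Step 2**
Reactants: 4 1-(2,4,6-trihydroxyphenyl)butan-1-one
Product: 6 2-butanoyl-3,5-dihydroxy-4,4-dimethylcyclohexa-2,5-dien-1-one (butyrylfilicinic acid), via monomethyl ketone 5 (not isolated)
Conditions: NaOMe (3.5 equiv), MeI (2.2 equiv), MeOH, 0 °C to rt; then 1 M HCl
Reagents that add atoms: iodomethane, CI
Why: Dearomatising gem-C-methylation of the phloroglucinol phenoxide, in which the second methyl group should enter at the carbon that already carries the first, because this gives the strongly acidic enolised triketone 6 whose anion resists further alkylation; under- and over-methylated material is to be removed by chromatography.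

**Step 3**
Reactants: 6 2-butanoyl-3,5-dihydroxy-4,4-dimethylcyclohexa-2,5-dien-1-one
Product: 7 2-butanoyl-6-[(dimethylamino)methyl]-3,5-dihydroxy-4,4-dimethylcyclohexa-2,5-dien-1-one hydroiodide
Conditions: CH2=NMe2+ I− (1.2 equiv), MeCN, 0 °C to rt (6 added slowly to the salt); filtration
Reagents that add atoms: N,N-dimethylmethyleneiminium iodide (Eschenmoser's salt), C=[N+](C)C.[I-]
Why: Mannich aminomethylation, in which the enol carbon C6 (the only ring C–H of 6) attacks the preformed iminium ion, and without added base the product should separate as its hydroiodide, a form in which the non-ionised enol does not expel the amine.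

**Step 4**
Reactants: 8 5-methoxyresorcinol (5-methoxybenzene-1,3-diol); 2 butyronitrile
Product: 10 1-(2,4-dihydroxy-6-methoxyphenyl)butan-1-one, via methoxy ketiminium chloride 9 (not isolated)
Conditions: ZnCl2 (0.3 equiv), HCl (g), Et2O, 0 °C; then H2O, reflux
Reagents that add atoms: water, O
Why: Hoesch acylation, in which the two equivalent ring carbons between OH and OMe (each para to the other hydroxyl) outnumber the single carbon between the two hydroxyls, so the 2,4-dihydroxy-6-methoxy ketone should be the main product; the symmetric 2,6-dihydroxy-4-methoxy isomer is to be removed by chromatography, and the methyl ether should survive these mild conditions.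

**Step 5**
Reactants: 7 Mannich base hydroiodide; 10 1-(2,4-dihydroxy-6-methoxyphenyl)butan-1-one
Product: 13 2-butanoyl-6-[(3-butanoyl-2,6-dihydroxy-4-methoxyphenyl)methyl]-3,5-dihydroxy-4,4-dimethylcyclohexa-2,5-dien-1-one, via free Mannich base 11 (not isolated), via enetrione 12 (not isolated)
Conditions: 10 (1.5 equiv), NaOMe (4 equiv), MeOH, 0 °C; 7 added in portions, 0 to 50 °C, N2 purge; then 1 M HCl
Reagents that add atoms: none
Why: Methoxide frees the Mannich base 11 from its salt, and E1cB loss of dimethylamine from its ammonium enolate form gives the 6-methylidene enetrione 12, a vinylogous ortho-quinone methide; the phenoxide of 10 adds through C3 in a conjugate addition, and tautomerisation restores the arene and the enolised triketone. The closest known reaction type is the alkylation of phenols and 1,3-dicarbonyl compounds by Mannich bases through elimination and Michael addition, the usual way to unsymmetrical methylene-bridged acylphloroglucinols. No ring is closed and no stereocentre is formed. The step needs C- over O-alkylation and C3 over C5 attack on the arene: the chelate between the 2-hydroxyl and the ketone fixes the C3=C4 enolate of the 4-oxygen, so C3, flanked by two oxygens and less hindered than C5 beside the methoxy group, should react, as in nuclear alkylation of resacetophenone-type ketones, while O-adducts should revert by retro-Michael cleavage. On the electrophile side only one enetrione can form because C6 was the sole ring C–H of 6; the symmetric dimer is held back because no free 6 is present, and the excess of 10 limits double alkylation.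

**Compound list**
1 | phloroglucinol (benzene-1,3,5-triol) | Oc1cc(O)cc(O)c1 | starting material
2 | butyronitrile (butanenitrile) | CCCC#N | starting material
3 | 1-(2,4,6-trihydroxyphenyl)butan-1-iminium chloride (not isolated) | CCCC(=[NH2+])c1c(O)cc(O)cc1O.[Cl-] | intermediate
4 | 1-(2,4,6-trihydroxyphenyl)butan-1-one | CCCC(=O)c1c(O)cc(O)cc1O | intermediate
5 | 1-(2,4,6-trihydroxy-3-methylphenyl)butan-1-one (not isolated) | CCCC(=O)c1c(O)cc(O)c(C)c1O | intermediate
6 | 2-butanoyl-3,5-dihydroxy-4,4-dimethylcyclohexa-2,5-dien-1-one (butyrylfilicinic acid) | CCCC(=O)C1=C(O)C(C)(C)C(O)=CC1=O | intermediate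
7 | 2-butanoyl-6-[(dimethylamino)methyl]-3,5-dihydroxy-4,4-dimethylcyclohexa-2,5-dien-1-one hydroiodide | CCCC(=O)C1=C(O)C(C)(C)C(O)=C(C[NH+](C)C)C1=O.[I-] | intermediate
8 | 5-methoxyresorcinol (5-methoxybenzene-1,3-diol) | COc1cc(O)cc(O)c1 | starting material
9 | 1-(2,4-dihydroxy-6-methoxyphenyl)butan-1-iminium chloride (not isolated) | CCCC(=[NH2+])c1c(O)cc(O)cc1OC.[Cl-] | intermediate
10 | 1-(2,4-dihydroxy-6-methoxyphenyl)butan-1-one | CCCC(=O)c1c(O)cc(O)cc1OC | intermediate
11 | 2-butanoyl-6-[(dimethylamino)methyl]-3,5-dihydroxy-4,4-dimethylcyclohexa-2,5-dien-1-one, free base (not isolated) | CCCC(=O)C1=C(O)C(C)(C)C(O)=C(CN(C)C)C1=O | intermediate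
12 | 2-butanoyl-3-hydroxy-4,4-dimethyl-6-methylidenecyclohex-2-ene-1,5-dione (not isolated) | CCCC(=O)C1=C(O)C(C)(C)C(=O)C(=C)C1=O | intermediate
13 | 2-butanoyl-6-[(3-butanoyl-2,6-dihydroxy-4-methoxyphenyl)methyl]-3,5-dihydroxy-4,4-dimethylcyclohexa-2,5-dien-1-one | CCCC(=O)C1=C(O)C(C)(C)C(O)=C(Cc2c(O)cc(OC)c(C(=O)CCC)c2O)C1=O | target

**Totals**
Total step count: 5. Longest linear sequence: 4 steps (steps 1, 2, 3 and 5); step 4 is a one-step branch.

**Steps most likely to fail**

Step 5. The enetrione may be captured by C5 of the arene or by both C3 and C5. Under base the methylene bridge may also reopen by retro-Michael cleavage and recombine, which would scramble the two halves. The fallback sets out from 10 and 6 and comes back at 13; it exchanges the roles of the halves. Ketone 10 would be aminomethylated (aq. CH2O, Me2NH, EtOH, rt) to 1-{3-[(dimethylamino)methyl]-2,4-dihydroxy-6-methoxyphenyl}butan-1-one F1. F1 is a stable compound that can be purified to a single regioisomer and assigned before material of the other half is committed. F1 would then be heated with 6 (dioxane, 90 °C, no strong base). Thermal loss of dimethylamine should give the ortho-quinone methide of the arene, and the enol carbon C6 of 6, its only nucleophilic carbon, should add to give 13. In this variant the bridge is closed at the filicinic side.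

Step 3. The Mannich base may lose the amine already during its formation or isolation, and the liberated enetrione would then be captured by unreacted 6 to give the symmetric methylene-bis dimer; a second aminomethylation at C6 is also possible. The fallback sets out from 6 and comes back at 12 and hence 13; it uses a sulfone in place of the amine as the leaving group. Compound 6 with aq. formaldehyde and sodium p-toluenesulfinate in HCO2H/H2O (the three-component sulfonylmethylation of C–H acidic 1,3-dicarbonyl compounds) should give the neutral, non-zwitterionic 2-butanoyl-3,5-dihydroxy-4,4-dimethyl-6-{[(4-methylphenyl)sulfonyl]methyl}cyclohexa-2,5-dien-1-one F2, which should be stable in acid. Added to the phenoxide of 10 (NaOMe, MeOH, 0 °C), F2 should eliminate sulfinate at low temperature to the same enetrione 12, which goes on to 13.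

Step 4. Acylation at the carbon between the two hydroxyls may compete, so that the 2,6-dihydroxy-4-methoxy isomer forms in quantity and is hard to remove. The fallback sets out from 4 and comes back at 10. Compound 4 with MOMCl (2.1 equiv) and iPr2NEt in CH2Cl2 should leave the ketone-chelated hydroxyl free and give 1-[2-hydroxy-4,6-bis(methoxymethoxy)phenyl]butan-1-one F3. Methylation of the remaining hydroxyl (Me2SO4, K2CO3, acetone, reflux) should give 1-[2-methoxy-4,6-bis(methoxymethoxy)phenyl]butan-1-one F4. HCl in MeOH at 50 °C should then remove both MOM groups to give 10, with the methoxy group fixed ortho to the ketone.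

**Further compounds**
F1 | step 5 | 1-{3-[(dimethylamino)methyl]-2,4-dihydroxy-6-methoxyphenyl}butan-1-one | CCCC(=O)c1c(O)c(CN(C)C)c(O)cc1OC
F2 | step 3 | 2-butanoyl-3,5-dihydroxy-4,4-dimethyl-6-{[(4-methylphenyl)sulfonyl]methyl}cyclohexa-2,5-dien-1-one | CCCC(=O)C1=C(O)C(C)(C)C(O)=C(CS(=O)(=O)c2ccc(C)cc2)C1=O
F3 | step 4 | 1-[2-hydroxy-4,6-bis(methoxymethoxy)phenyl]butan-1-one | CCCC(=O)c1c(O)cc(OCOC)cc1OCOC
F4 | step 4 | 1-[2-methoxy-4,6-bis(methoxymethoxy)phenyl]butan-1-one | CCCC(=O)c1c(OC)cc(OCOC)cc1OCOC
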